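Remark on the chemistry: ring positions C1 to C6 are those of the target throughout (C1 is the benzylic carbon), and the alkene geometry of compounds 2, 3 and 4 is left undefined because those carbons end up as ring atoms. Compound numbers are those of the steps and of the list after them; 16 is the target.

## Analysis of the target

Compound 16 is a pyrrolidin-2-one whose nitrogen carries a benzyl group, and the benzene ring of that group has no hydrogen left. Counted from the benzylic carbon, it bears CH2N at C1, bromine at C2, hydroxyl at C3 and C4, and bromine at C5 and C6. There is no stereocentre, so the problem is purely one of constitution: six substituents in the right order around one ring. The C3/C4 catechol is the sensitive part, since it is easily oxidised to an ortho-quinone, most of all by the halogen needed for the C–Br bonds. The C4 hydroxyl is para to C1, so the benzylic C–N bond is that of a para-hydroxybenzyl amide: it can ionise towards a quinone methide under hot acid, and C1 is itself open to ipso attack by electrophiles. The five-membered lactam tolerates Lewis acids and mild base but would open in hot aqueous hydroxide or mineral acid. The difficulty is to fix the two oxygens and the side chain relative to each other with certainty, and then to bring in three bromines without over-oxidation. The strategy reads the ring as two three-carbon pieces: C2–C3–C4 is the carbon run of the 4-methoxyacetoacetate 1, whose ester carbon sits on C2 and later gives way to bromine, and C5–C6–C1 is a β-methoxy enone whose carbonyl carbon (C1) already carries the CH2N arm.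

## Retrosynthetic reasoning

**16 to 15.** The three C–Br bonds are cut first. In 15, C5 is ortho to the C4 hydroxyl, C6 is para to the C3 hydroxyl, and C2 is ortho to the C3 hydroxyl but occupied by a carboxyl group. An electrophilic halogen that attacks a carboxyl-bearing carbon ortho to a phenol displaces the carboxyl group, so one halogenation of 15 should fill all three positions. This turns the ester that the ring construction leaves on C2 into a placeholder for bromine. The forward reaction must brominate three times without oxidising the catechol or dislodging the benzylic arm.

**15 to 14 to 13.** Two O–CH3 bonds are cut next. The ester of 13 is cleaved at the methyl–oxygen bond and not at the acyl–oxygen bond. Its carbonyl is flanked on both sides (C1 and C3 substituents) and would sit next to a phenoxide in base, so attack at the carbonyl would need forcing aqueous alkali that endangers the lactam. Attack of a soft nucleophile on the methyl group is indifferent to that crowding. The aryl methyl ether at C4 is then cleaved with a boron Lewis acid. It is removed before the halogenation so that C5 becomes ortho to a free hydroxyl and all three brominations run under mild conditions.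

**13 to 4 and 10.** The ring bonds C4–C5 and C1–C2 are cut. This divides the arene into a 1,3-dinucleophile (4, carrying both oxygens and the ester) and a 1,3-dielectrophile (10, carrying the side chain on its carbonyl carbon). The polarity of each new bond is matched, and the aromatic oxidation level arises from two eliminations with no redox step. A cut between C3 and C4 would separate the two oxygens and was not considered further. The forward reaction has to send the methoxy-bearing terminus of 4 to the β-carbon of 10 and the central carbon of 4 to the ketone.

**4 to 2 to 1.** Two O–Si bonds are cut, one at a time. The ketone enol of 1 is silylated first, then the extended ester dienolate 3. This is the standard access to such dienes from a β-keto ester and adds no carbon.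

**10 to 9 to 7 and 8, and 7 to 5.** The enol ether C–O bond of 10 is traced to conjugate addition of the alcohol to the terminal ynone 9. The ynone is cut between carbonyl and alkyne into the N-methoxy-N-methyl amide 7 and the Grignard reagent 8, and 7 comes from acid 5 by amide formation through 6. An ynone is preferred to formylation of a methyl ketone because the CH2 between ketone and lactam nitrogen is the more acidic site. A condensation would therefore start on the wrong side, whereas the alkyne fixes where the one-carbon terminus sits.

## Alternatives that were turned down

**Alternative 1: glycol double substitution on a perbrominated arene.**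
- Disconnection: the C3–O and C4–O bonds are traced to two aryl bromides of 1-[(pentabromophenyl)methyl]pyrrolidin-2-one A1 and to ethane-1,2-diol A2.
- Forward key step: A2 with a carbonate base in a hot dipolar aprotic solvent displaces one ring bromide, and the pendant hydroxyl displaces the neighbouring one. This gives the dihydrobenzodioxin A3, whose ethylene bridge must then be removed.
- For: it is the shortest route, since A1 is one N-alkylation away from a commercial perbrominated benzyl halide. All three bromines are present from the start, so no catechol ever meets an electrophilic halogen. On both points it is stronger than the chosen route.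
- Against: there are five C–Br sites and no activating group. Attack at C3 puts the negative charge of the σ-adduct on three bromine-bearing carbons, while attack at C4 puts it on the alkyl-bearing C1, so the first substitution probably goes meta to the side chain as needed. The ring closure can then go to C2 or to C4 with little to tell them apart, and the 2,3-dioxygenated isomer would be hard to separate. Hot base next to a benzylic CH2 flanked by two bromines invites halogen migration and reductive debromination. The ethylene bridge of a benzodioxin is among the most stubborn catechol protections, and conditions that open it are likely to break the para-oxybenzyl C–N bond as well.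
- Comparison: the chosen route is about twice as long, but the place of each substituent follows from the connectivity of 4 and 10 and not from a weak substituent effect.

**Alternative 2: oxalate and adipate double Claisen condensation.**
- Disconnection: the bonds C2–C3 and C4–C5 are cut, building the ring from the 3-substituted adipate A4 and diethyl oxalate A5.
- Forward key step: an alkoxide base condenses A5 with both α-carbons of A4 to give the bis-enol A6. Dehydrogenation to the aromatic diester, ester cleavage, two decarboxylative brominations and one ordinary bromination at C6 would follow.
- For: the chemistry is classical and the reagents cheap. The two oxygens arrive together, and ring formation raises no regiochemical question because both α-carbons of A4 must react. On that point it is stronger than the chosen route, which depends on a 1,4- versus 1,2-attack.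
- Against: A4 is not commercial and needs several steps. The Claisen step at the α-carbon next to the branch is hindered. The α-methylene of the lactam is itself a donor towards an oxalate under alkoxide, so chemoselectivity is doubtful. A6 is two hydrogens short of an arene and needs an oxidant in the presence of an enediol, and two carboxyl groups must be removed instead of one.
- Comparison: the chosen route reaches the aromatic oxidation level directly by loss of the enone methoxy group and dehydration, carries one placeholder instead of two, and starts from two commercial compounds.

**Alternative 3: thiophene dioxide and bromoalkyne cycloaddition.**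
- Disconnection: the bonds C1–C2 and C5–C6 are cut, giving 2,5-dibromo-3,4-dimethoxythiophene 1,1-dioxide A7 and the N-(3-bromopropargyl) lactam A8.
- Forward key step: a Diels–Alder addition of A7 across the triple bond of A8, followed by cheletropic loss of the sulfonyl bridge, gives the hexasubstituted arene A9. One ether cleavage then reaches the target.
- For: it is the most convergent plan. The diene is symmetric, so there is no regiochemistry to control, and the bromines are placed by connectivity with no late halogenation. On convergence and on the endgame it is stronger than the chosen route.
- Against: A7 requires oxidation of an electron-rich dibromothiophene to its dioxide, which needs very strong oxygen-transfer reagents, and alkoxy-substituted thiophene dioxides are labile. The two donor groups raise the LUMO of a diene that reacts best in the inverse-demand sense. A8 is neither electron-rich nor strongly electron-poor, and 1-bromoalkynes do not tolerate prolonged heating. The transition state has to assemble six substituents around the new ring, and dimerisation of A7 competes.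
- Comparison: both partners and the cycloaddition would need development. The chosen route uses partners made by routine enolate and silylation chemistry and a benzannulation whose regiochemical course is established for this substrate class.

Key step: step 6

## Route

Step 1
Reactants: 1 methyl 4-methoxy-3-oxobutanoate
Product: 2 methyl 4-methoxy-3-(trimethylsilyloxy)but-2-enoate
Conditions: Me3SiCl, Et3N, toluene, 20 °C
Reagents that add atoms: chlorotrimethylsilane, C[Si](C)(C)Cl
Why: O-silylation of the enol of a β-keto ester under soft enolisation with an amine base, the standard first stage of bis(silyloxy) diene synthesis; the ketone oxygen is silylated because its enol is conjugated with the ester.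

Step 2
Reactants: 2 methyl 4-methoxy-3-(trimethylsilyloxy)but-2-enoate
Product: 4 1,4-dimethoxy-1,3-bis(trimethylsilyloxy)buta-1,3-diene, via lithium dienolate 3 (not isolated)
Conditions: LiN(iPr)2, THF, −78 °C; then Me3SiCl, −78 to 20 °C
Reagents that add atoms: chlorotrimethylsilane, C[Si](C)(C)Cl
Why: Kinetic deprotonation at the γ-CH2 (between the methoxy group and the silyl enol ether) gives the extended ester dienolate 3, which is silylated on oxygen; this is the standard second stage of 1,3-bis(silyloxy) diene synthesis, and the moisture-sensitive diene is used without chromatography.

Step 3
Reactants: 5 (2-oxopyrrolidin-1-yl)acetic acid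
Product: 7 N-methoxy-N-methyl-2-(2-oxopyrrolidin-1-yl)acetamide, via acyl imidazolide 6 (not isolated)
Conditions: 1,1'-carbonyldiimidazole, CH2Cl2, 20 °C; then MeNH(OMe)·HCl, 20 °C
Reagents that add atoms: N,O-dimethylhydroxylamine hydrochloride, CNOC.Cl
Why: Amide formation through acyl imidazolide 6, whose imidazolyl group comes from the carbonyldiimidazole; the lactam nitrogen is fully substituted, so no oxazolone can form and the acid is activated cleanly.

Step 4
Reactants: 7 N-methoxy-N-methyl-2-(2-oxopyrrolidin-1-yl)acetamide; 8 ethynylmagnesium bromide
Product: 9 1-(2-oxobut-3-yn-1-yl)pyrrolidin-2-one
Conditions: THF, −20 to 0 °C; inverse quench into cold aq NaHSO4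
Reagents that add atoms: none
Why: Acyl substitution of an N-methoxy-N-methyl amide by an alkynyl Grignard reagent; the magnesium chelate of the first adduct lasts until the quench so no second addition occurs, the acidic inverse quench protonates the released hydroxylamine before it can add to the ynone, and the far less electrophilic lactam is left alone.

Step 5
Reactants: 9 1-(2-oxobut-3-yn-1-yl)pyrrolidin-2-one
Product: 10 (E)-1-(4-methoxy-2-oxobut-3-en-1-yl)pyrrolidin-2-one
Conditions: MeOH (3 equiv), DABCO (10 mol %), CH2Cl2, 0 to 20 °C
Reagents that add atoms: methanol, CO
Why: Amine-catalysed conjugate addition of an alcohol to a terminal ynone: DABCO adds to the alkyne terminus, the zwitterion deprotonates methanol, and methoxide addition with loss of DABCO should give the more stable (E)-β-methoxy enone; the ynone has no propargylic hydrogen, so no allene can form.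

Step 6
Reactants: 4 1,4-dimethoxy-1,3-bis(trimethylsilyloxy)buta-1,3-diene; 10 (E)-1-(4-methoxy-2-oxobut-3-en-1-yl)pyrrolidin-2-one
Product: 13 methyl 2-hydroxy-3-methoxy-6-[(2-oxopyrrolidin-1-yl)methyl]benzoate, via open-chain enone keto ester 11 (not isolated), via cyclic aldol adduct 12 (not isolated)
Conditions: 4 (1.5 equiv), TiCl4 (2.2 equiv), CH2Cl2, −78 to 20 °C; then 10% aq HCl
Reagents that add atoms: none
Why: The closest known reaction type is the TiCl4-mediated formal (3+3) cyclocondensation of 1,3-bis(silyloxy)buta-1,3-dienes with 3-alkoxy-2-en-1-ones, which gives 6-substituted salicylates. TiCl4, used in excess because the lactam carbonyl binds the first equivalent, coordinates the ketone oxygen of 10 and sharpens its vinylogous-ester polarisation, so the methoxy-bearing terminus of 4 (its most nucleophilic carbon) adds to the β-carbon in a Mukaiyama–Michael step that forms the C4–C5 bond; the resulting titanium enolate then expels the β-methoxy group as methanol and leaves 11, present in the flask as its silyl ketene acetal or titanium enolate. The Lewis acid equilibrates the alkene of 11, and in the Z isomer the ester-side enolate carbon (the former central carbon of 4) lies next to the re-formed ketone. Attack there is a 6-(enolexo)-exo-trig aldol closure that forms the C1–C2 bond and the only ring, giving 12. Loss of water from 12 and enolisation of the resulting cyclohexadienone aromatise the ring to 13. No stereocentre survives: the methoxy-bearing carbon of 11 and the three stereocentres of 12 are uncontrolled and all become sp2. The selectivity that matters is regiochemical (terminus to β-carbon, central carbon to ketone); it is secured by the leaving group on the unsubstituted β-carbon and by the lower reactivity of the ketone flanked by the CH2N group, and it places the side chain ortho to the ester and para to the methoxy-bearing carbon.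

Step 7
Reactants: 13 methyl 2-hydroxy-3-methoxy-6-[(2-oxopyrrolidin-1-yl)methyl]benzoate
Product: 14 2-hydroxy-3-methoxy-6-[(2-oxopyrrolidin-1-yl)methyl]benzoic acid
Conditions: LiI, pyridine, 115 °C; then aq HCl
Reagents that add atoms: none
Why: SN2 dealkylation of a methyl ester by iodide (alkyl–oxygen cleavage), the classical method for benzoates with both ortho positions substituted; lithium held between the phenol and ester oxygens activates the ester, and the lactam and the aryl methyl ether should not react at this temperature.

Step 8
Reactants: 14 2-hydroxy-3-methoxy-6-[(2-oxopyrrolidin-1-yl)methyl]benzoic acid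
Product: 15 2,3-dihydroxy-6-[(2-oxopyrrolidin-1-yl)methyl]benzoic acid
Conditions: BBr3 (5 equiv), CH2Cl2, −78 to 0 °C; then H2O
Reagents that add atoms: none
Why: Lewis-acid cleavage of an aryl methyl ether: boron binds the ether oxygen next to the phenol (a cyclic borate forms), bromide attacks the methyl group, and hydrolysis on work-up frees the catechol; the excess covers the acid, phenol and lactam sites, and a premature loss of the carboxyl group would be harmless because that position is brominated in step 9.

Step 9
Reactants: 15 2,3-dihydroxy-6-[(2-oxopyrrolidin-1-yl)methyl]benzoic acid
Product: 16 1-[(2,3,6-tribromo-4,5-dihydroxyphenyl)methyl]pyrrolidin-2-one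
Conditions: Br2 (3.3 equiv), AcOH/H2O, 0 to 20 °C; then aq Na2S2O4
Reagents that add atoms: bromine, BrBr
Why: Electrophilic aromatic bromination at C5 (ortho to the C4 hydroxyl) and C6 (para to the C3 hydroxyl), together with decarboxylative ipso-bromination at C2 (ortho to the C3 hydroxyl), the reaction by which salicylic acids give bromophenols in aqueous bromine; after three substitutions no ring position is free, and the dithionite wash should return any ortho-quinone to the catechol.

## Compound list

1 | methyl 4-methoxy-3-oxobutanoate | COCC(=O)CC(=O)OC | starting material
2 | methyl 4-methoxy-3-(trimethylsilyloxy)but-2-enoate (alkene geometry immaterial) | COCC(O[Si](C)(C)C)=CC(=O)OC | intermediate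
3 | lithium 1,4-dimethoxy-3-(trimethylsilyloxy)buta-1,3-dien-1-olate (alkene geometry immaterial) | COC=C(O[Si](C)(C)C)C=C(OC)[O-].[Li+] | intermediate (not isolated)
4 | 1,4-dimethoxy-1,3-bis(trimethylsilyloxy)buta-1,3-diene (mixture of alkene isomers, immaterial) | COC=C(O[Si](C)(C)C)C=C(OC)O[Si](C)(C)C | intermediate
5 | (2-oxopyrrolidin-1-yl)acetic acid | O=C(O)CN1CCCC1=O | starting material
6 | 1-[2-(1H-imidazol-1-yl)-2-oxoethyl]pyrrolidin-2-one | O=C(CN1CCCC1=O)n1ccnc1 | intermediate (not isolated)
7 | N-methoxy-N-methyl-2-(2-oxopyrrolidin-1-yl)acetamide | CON(C)C(=O)CN1CCCC1=O | intermediate
8 | ethynylmagnesium bromide | C#C[Mg]Br | starting material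
9 | 1-(2-oxobut-3-yn-1-yl)pyrrolidin-2-one | C#CC(=O)CN1CCCC1=O | intermediate
10 | (E)-1-(4-methoxy-2-oxobut-3-en-1-yl)pyrrolidin-2-one | CO/C=C/C(=O)CN1CCCC1=O | intermediate
11 | methyl (5Z)-4-methoxy-3,7-dioxo-8-(2-oxopyrrolidin-1-yl)oct-5-enoate (racemic; drawn as the free keto ester) | COC(=O)CC(=O)C(OC)/C=C\C(=O)CN1CCCC1=O | intermediate (not isolated)
12 | methyl 2-hydroxy-5-methoxy-6-oxo-2-[(2-oxopyrrolidin-1-yl)methyl]cyclohex-3-ene-1-carboxylate (mixture of diastereomers) | COC(=O)C1C(=O)C(OC)C=CC1(O)CN1CCCC1=O | intermediate (not isolated)
13 | methyl 2-hydroxy-3-methoxy-6-[(2-oxopyrrolidin-1-yl)methyl]benzoate | COC(=O)c1c(O)c(OC)ccc1CN1CCCC1=O | intermediate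
14 | 2-hydroxy-3-methoxy-6-[(2-oxopyrrolidin-1-yl)methyl]benzoic acid | COc1ccc(CN2CCCC2=O)c(C(=O)O)c1O | intermediate
15 | 2,3-dihydroxy-6-[(2-oxopyrrolidin-1-yl)methyl]benzoic acid | O=C(O)c1c(O)c(O)ccc1CN1CCCC1=O | intermediate
16 | 1-[(2,3,6-tribromo-4,5-dihydroxyphenyl)methyl]pyrrolidin-2-one | O=C1CCCN1Cc1c(Br)c(O)c(O)c(Br)c1Br | target

## Step count and least certain steps

Total step count: 9. Longest linear sequence: 7 steps (steps 3, 4, 5, 6, 7, 8 and 9, from acid 5); the diene branch (steps 1 and 2) joins at step 6.

**Step 6 (key step).** Several things could go wrong:
- The lactam carbonyl may bind the Lewis acid so firmly that the ketone of 10 is not activated, and 4 is then merely desilylated.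
- Lewis-acid-assisted enolisation of the CH2 between ketone and lactam nitrogen may lead to self-condensation of 10.
- Attack of the diene terminus at the ketone carbon instead of the β-carbon would move the side chain next to the methoxy group.
- The sequence may stall at the open-chain stage if E to Z equilibration of 11 is slow.

The fallback keeps the benzannulation but brings in the lactam afterwards, so that TiCl4 never meets it. It sets out from 4 and returns at 15. Diene 4 and commercial (E)-4-methoxybut-3-en-2-one under the same TiCl4 conditions should give methyl 2-hydroxy-3-methoxy-6-methylbenzoate F1, the same benzannulation on the simplest enone of the class. Methylation of the phenol (MeI, K2CO3, acetone) gives methyl 2,3-dimethoxy-6-methylbenzoate F2. Radical benzylic bromination (N-bromosuccinimide, azobisisobutyronitrile, PhCF3, 80 °C) gives methyl 6-(bromomethyl)-2,3-dimethoxybenzoate F3. N-alkylation of pyrrolidin-2-one (NaH, DMF) gives methyl 2,3-dimethoxy-6-[(2-oxopyrrolidin-1-yl)methyl]benzoate F4. Ester dealkylation as in step 7 (LiI, pyridine) gives 2,3-dimethoxy-6-[(2-oxopyrrolidin-1-yl)methyl]benzoic acid F5, and BBr3 cleaves both aryl methyl ethers to give 15.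

**Step 4.** The Grignard reagent may deprotonate the CH2 of 7 instead of adding, the released hydroxylamine may add to the ynone during the quench, and the terminal ynone may polymerise on concentration. The fallback avoids a basic organometallic reagent; it sets out from 5 and returns at 10. Acid 5 with oxalyl chloride and catalytic DMF gives (2-oxopyrrolidin-1-yl)acetyl chloride F6. Acyl Sonogashira coupling of F6 with ethynyltrimethylsilane (PdCl2(PPh3)2, CuI, Et3N, THF) gives 1-[2-oxo-4-(trimethylsilyl)but-3-yn-1-yl]pyrrolidin-2-one F7. Methanol with catalytic K2CO3 removes the silyl group and adds across the triple bond in one operation to give 10.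

**Step 5.** A second addition of methanol may give the acetal, and the ynone may oligomerise under the nucleophilic catalyst. The fallback makes the over-addition the goal; it sets out from 9 and returns at 13. Compound 9 in methanol with catalytic NaOMe is driven to 1-(4,4-dimethoxy-2-oxobutyl)pyrrolidin-2-one F8. With 4 and TiCl4, the acetal of F8 ionises to an oxocarbenium ion that the diene terminus attacks, and the same aldol closure and aromatisation lead to 13.

**Step 9.** Bromine may oxidise the catechol to the ortho-quinone, which can tautomerise to a quinone methide and lose the lactam. Ipso attack at C1 (para to the C4 hydroxyl) may cleave the benzylic arm, and ipso substitution at C2 may be incomplete in the acidic medium. The fallback brominates while C4 is still a methyl ether; it sets out from 14 and returns at 16. Compound 14 with excess Br2 in AcOH/H2O, warmed for the third bromine (the one ortho to the methoxy group), should give 1-[(2,3,6-tribromo-5-hydroxy-4-methoxyphenyl)methyl]pyrrolidin-2-one F9 with loss of the carboxyl group. BBr3 then cleaves the ether of F9 to give 16, the usual last step for bromophenols.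

**Step 7.** The dealkylation may be slow, and partial loss of the carboxyl group or partial ether cleavage at 115 °C may give mixtures. The fallback sets out from 13 and returns at 15: excess BBr3 at 20 to 40 °C cleaves the aryl ether and, with boron chelated between the phenol oxygen and the ester carbonyl, the ester methyl group as well. It makes no compound outside the list (F0).

## Further compounds

F1 | step 6 | methyl 2-hydroxy-3-methoxy-6-methylbenzoate | COC(=O)c1c(O)c(OC)ccc1C
F2 | step 6 | methyl 2,3-dimethoxy-6-methylbenzoate | COC(=O)c1c(OC)c(OC)ccc1C
F3 | step 6 | methyl 6-(bromomethyl)-2,3-dimethoxybenzoate | COC(=O)c1c(OC)c(OC)ccc1CBr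
F4 | step 6 | methyl 2,3-dimethoxy-6-[(2-oxopyrrolidin-1-yl)methyl]benzoate | COC(=O)c1c(OC)c(OC)ccc1CN1CCCC1=O
F5 | step 6 | 2,3-dimethoxy-6-[(2-oxopyrrolidin-1-yl)methyl]benzoic acid | COc1ccc(CN2CCCC2=O)c(C(=O)O)c1OC
F6 | step 4 | (2-oxopyrrolidin-1-yl)acetyl chloride | O=C(Cl)CN1CCCC1=O
F7 | step 4 | 1-[2-oxo-4-(trimethylsilyl)but-3-yn-1-yl]pyrrolidin-2-one | C[Si](C)(C)C#CC(=O)CN1CCCC1=O
F8 | step 5 | 1-(4,4-dimethoxy-2-oxobutyl)pyrrolidin-2-one | COC(OC)CC(=O)CN1CCCC1=O
F9 | step 9 | 1-[(2,3,6-tribromo-5-hydroxy-4-methoxyphenyl)methyl]pyrrolidin-2-one | COc1c(O)c(Br)c(CN2CCCC2=O)c(Br)c1Br
F0 | step 7 | none | none
A1 | alternative 1 | 1-[(2,3,4,5,6-pentabromophenyl)methyl]pyrrolidin-2-one | O=C1CCCN1Cc1c(Br)c(Br)c(Br)c(Br)c1Br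
A2 | alternative 1 | ethane-1,2-diol | OCCO
A3 | alternative 1 | 1-[(5,7,8-tribromo-2,3-dihydro-1,4-benzodioxin-6-yl)methyl]pyrrolidin-2-one | O=C1CCCN1Cc1c(Br)c2OCCOc2c(Br)c1Br
A4 | alternative 2 | diethyl 3-[(2-oxopyrrolidin-1-yl)methyl]hexanedioate (racemic) | CCOC(=O)CCC(CN1CCCC1=O)CC(=O)OCC
A5 | alternative 2 | diethyl oxalate | CCOC(=O)C(=O)OCC
A6 | alternative 2 | diethyl 2,3-dihydroxy-5-[(2-oxopyrrolidin-1-yl)methyl]cyclohexa-1,3-diene-1,4-dicarboxylate (racemic) | CCOC(=O)C1=C(O)C(O)=C(C(=O)OCC)C(CN2CCCC2=O)C1
A7 | alternative 3 | 2,5-dibromo-3,4-dimethoxythiophene 1,1-dioxide | COC1=C(Br)S(=O)(=O)C(Br)=C1OC
A8 | alternative 3 | 1-(3-bromoprop-2-yn-1-yl)pyrrolidin-2-one | BrC#CCN1CCCC1=O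
A9 | alternative 3 | 1-[(2,3,6-tribromo-4,5-dimethoxyphenyl)methyl]pyrrolidin-2-one | O=C1CCCN1Cc1c(Br)c(OC)c(OC)c(Br)c1Br
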